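**Retrosynthetic overview**

1. Numbering: ring B (five-membered) is C1–C2–C3=C4(C16)–C5; ring A (seven-membered) is C5–C6(OH)–C7–C8–C9(OAc)–C10(=C18H2)–C1; the side chain C11(Me)–C12(OAc)–C13–C14=C15 sits on C7.
2. Key disconnection: C10–C1 and C8–C7 are made together, by rhodium-carbenoid cyclopropanation of C1=C5 and Cope ring expansion of the resulting cis-divinylcyclopropane (C10–C1–C5) to ring A.
3. Enabling feature: C2 of ring B, a CH2 next to C1 in the target, carries a temporary oxygen. Its ester with C18 (the future exocyclic methylene carbon) holds the C18–C10–C9–C8 silyloxyvinyl diazo unit allylic to C1=C5, and C5 carries the (Z)-C6(OSi)=C7 enol ether.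
4. Ring order: ring B (from a 4-silyloxycyclopentenone), then cyclopropane plus temporary γ-lactone (C18–O–C2), then ring A. The lactone later leaves C2 as a carboxylate (E1cB from the C4 ketone); C4=O becomes C3=C4–C16 and the C18 ester becomes the methylene.
5. C11/C12 come from a syn-crotylation (cis-lactone 5); C1 from the tether, C7 from the Cope boat, C5 by epimerisation, C6 and C9 by reductions.

Key step: step 13

Assumption: the Ipc2BOMe enantiomer written in step 2 is taken to be the one that delivers (3S,4S)-3; if the sense of induction is the reverse, its antipode is used with no other change.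

**Route**

Step 1
Reactants: 1 4-methylpent-3-en-1-ol
Product: 2 4-methylpent-3-enal
Conditions: Dess–Martin periodinane, NaHCO3, CH2Cl2, 0 °C; used crude
Reagents that add atoms: none
Why: Dess–Martin oxidation under buffered, non-basic conditions should give the β,γ-unsaturated aldehyde without moving the double bond into conjugation.

Step 2
Reactants: 2 4-methylpent-3-enal
Product: 3 (3S,4S)-syn homoallylic alcohol
Conditions: cis-2-butene, KOt-Bu, n-BuLi, THF, −78 → −45 °C; (+)-Ipc2BOMe; BF3·OEt2; then 2, −78 °C; NaOH, H2O2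
Reagents that add atoms: cis-but-2-ene, C/C=C\C
Why: Brown (Z)-crotylboration through a chair Zimmerman–Traxler transition state: the (Z)-crotyl geometry gives the syn pair and the isopinocampheyl groups select the aldehyde face, which sets C11 and C12.

Step 3
Reactants: 3 (3S,4S)-syn homoallylic alcohol
Product: 4 (3S,4S)-1,4-diol
Conditions: 9-BBN, THF, 0 °C → rt; then NaOH, H2O2, 0 °C
Reagents that add atoms: hydrogen peroxide, OO
Why: Anti-Markovnikov hydroboration–oxidation with 9-BBN should take the terminal alkene only and leave the trisubstituted alkene untouched.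

Step 4
Reactants: 4 (3S,4S)-1,4-diol
Product: 5 cis-lactone
Conditions: TEMPO (cat.), PhI(OAc)2, CH2Cl2, rt
Reagents that add atoms: none
Why: Oxoammonium oxidation of the primary alcohol, lactol formation and a second oxidation (oxidative lactonisation of a 1,4-diol) should give the γ-lactone without touching C11 or C12.

Step 5
Reactants: 6 (R)-4-silyloxycyclopentenone
Product: 7 2-iodo enone
Conditions: I2, pyridine, CH2Cl2, 0 °C → rt
Reagents that add atoms: iodine, II
Why: α-Iodination of the enone by conjugate addition of pyridine, iodination of the enolate and elimination is standard for 4-silyloxycyclopentenones.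

Step 6
Reactants: 7 2-iodo enone
Product: 8 iodo ketal
Conditions: (TMSOCH2)2, TMSOTf (cat.), CH2Cl2, −78 → −20 °C
Reagents that add atoms: 1,2-bis(trimethylsilyloxy)ethane, C[Si](C)(C)OCCO[Si](C)(C)C
Why: Aprotic Noyori ketalisation should protect C4 without β-elimination of the silyloxy group or migration of the double bond.

Step 7
Reactants: 8 iodo ketal; 5 cis-lactone
Product: 10 hydroxy enone, via alkenyllithium 9 (not isolated)
Conditions: t-BuLi, Et2O, −78 °C; then 5, −78 °C; aq. NH4Cl
Reagents that add atoms: none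
Why: Iodine–lithium exchange and acylation of the alkenyllithium by the lactone should stop at the ketone, because the tetrahedral lithium lactolate survives at −78 °C; this joins C5 to C6.

Step 8
Reactants: 10 hydroxy enone
Product: 11 C12 acetate
Conditions: Ac2O, DMAP (cat.), pyridine, CH2Cl2, 0 °C → rt
Reagents that add atoms: acetic anhydride, CC(=O)OC(C)=O
Why: Acetylation traps the open hydroxy ketone form and masks O-12 so that only O-2 is free for the tether.

Step 9
Reactants: 11 C12 acetate
Product: 12 C2 alcohol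
Conditions: HF·pyridine, pyridine, THF, 0 °C → rt
Reagents that add atoms: none
Why: Buffered fluoride should remove the allylic secondary silyl ether and leave ketal, acetate and enone alone.

Step 10
Reactants: 12 C2 alcohol
Product: 13 acetoacetate
Conditions: 2,2,6-trimethyl-4H-1,3-dioxin-4-one, PhMe, 110 °C
Reagents that add atoms: 2,2,6-trimethyl-4H-1,3-dioxin-4-one, CC1=CC(=O)OC(C)(C)O1
Why: Thermal retro-[4+2] of the dioxinone gives acetylketene, which the C2 hydroxyl traps as the acetoacetate; this brings in C18, C10, C9 and C8.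

Step 11
Reactants: 13 acetoacetate
Product: 14 diazoacetoacetate
Conditions: 4-acetamidobenzenesulfonyl azide, Et3N, MeCN, 0 °C → rt
Reagents that add atoms: 4-acetamidobenzenesulfonyl azide, CC(=O)Nc1ccc(cc1)S(=O)(=O)N=[N+]=[N-]
Why: Regitz diazo transfer to the 1,3-dicarbonyl carbon is reliable and tolerates the enone and the acetate.

Step 12
Reactants: 14 diazoacetoacetate
Product: 15 diazo bis(silyl enol ether)
Conditions: TBSOTf, Et3N, CH2Cl2, −78 → 0 °C; used without chromatography
Reagents that add atoms: tert-butyldimethylsilyl triflate, CC(C)(C)[Si](C)(C)OS(=O)(=O)C(F)(F)F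
Why: Soft enolisation should silylate the diazo keto ester to the 3-silyloxy-2-diazobut-3-enoate and the enone at C7 (kinetic α′ site) to the cross-conjugated (Z)-silyl dienol ether; the Z geometry is needed for C7 in step 13.

Step 13
Reactants: 15 diazo bis(silyl enol ether)
Product: 17 tricyclic lactone, via cyclopropane lactone 16 (not isolated)
Conditions: Rh2(OAc)4 (1 mol %), CH2Cl2, 40 °C, slow addition of 15; then PhMe, 80 °C if 16 persists
Reagents that add atoms: none
Why: Rh2(OAc)4 converts the diazo ester into a donor/acceptor rhodium vinylcarbenoid at C10, which cyclopropanates the allylic C1=C5 bond through the five-membered lactone that the C2–O–C18 ester imposes ([2+1] closure giving cyclopropane C10–C1–C5 and the γ-lactone together). The cis-1,2-divinylcyclopropane 16 then undergoes a boat [3,3] Cope rearrangement that breaks C10–C5 and joins C8 to C7, closing ring A as a cyclohepta-1,4-diene by three-to-seven ring expansion. The closest known reactions are the intramolecular tandem cyclopropanation/Cope rearrangement of 2,4-dienyl vinyldiazoacetates and the intramolecular cyclopropanation of cyclopent-2-enyl diazoacetates. C1 is set by the tether (the carbenoid is delivered to the face of ring B syn to O-2), and C7 by the boat transition state with the (Z)-enol ether (C11 outside, H-7 inside, so H-7 ends cis to H-1). The step needs attack on C1=C5 and not on the electron-rich C6=C7 enol ether or a C3–H bond, and it needs the two vinyl groups cis. The tether secures both: only C1=C5 is reached through a five-membered ring, and the cis-fused lactone puts its carbonyl on the face of C2 and C4, so the silyloxyvinyl group on C10 and the C6=C7 alkenyl group on C5 share the other face.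

Step 14
Reactants: 17 tricyclic lactone
Product: 19 trans-fused C6 ketone, via cis-fused ketone 18 (not isolated)
Conditions: aq. HCl (0.2 M), THF, 0 °C; then DBU (0.5 equiv), CH2Cl2, rt
Reagents that add atoms: none
Why: Acid should protonate only the ketone-derived silyl enol ether at C5 (the push–pull C9 silyl enol ether of the lactone is far less basic at carbon), and DBU should then epimerise C5 to the trans ring fusion, because the cis isomer holds O-2, C10 and C6 all cis on ring B.

Step 15
Reactants: 19 trans-fused C6 ketone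
Product: 20 C6 alcohol
Conditions: NaBH4, MeOH/THF, −20 °C
Reagents that add atoms: none
Why: Hydride should attack the C6 carbonyl from the face opposite the C7 side chain, giving the 6-alcohol cis to the side chain as in the target, while lactone, acetate and ketal survive.

Step 16
Reactants: 20 C6 alcohol
Product: 21 C6 silyl ether
Conditions: TBSOTf, 2,6-lutidine, CH2Cl2, −78 → 0 °C
Reagents that add atoms: tert-butyldimethylsilyl triflate, CC(C)(C)[Si](C)(C)OS(=O)(=O)C(F)(F)F
Why: The silyl triflate should silylate the hindered secondary alcohol, which must be masked (and made a poor leaving group) before the C4 ketone is set free.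

Step 17
Reactants: 21 C6 silyl ether
Product: 24 cyclopentenone methyl ester, via C4 ketone 22 (not isolated), via carboxylic acid 23 (not isolated)
Conditions: In(OTf)3 (2 mol %), acetone, rt; then Et3N, CH2Cl2, 0 °C; then TMSCHN2, MeOH/PhMe, 0 °C
Reagents that add atoms: (trimethylsilyl)diazomethane, C[Si](C)(C)C=[N+]=[N-]
Why: Transketalisation frees the C4 ketone, whose C3 enolate expels the C2 carboxylate (E1cB; the acyloxy group leaves far more readily than the C6 silyloxy group), which opens the temporary lactone and removes O-2; esterification fixes C18 as the methyl ester.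

Step 18
Reactants: 24 cyclopentenone methyl ester
Product: 26 alkenyl triflate, via lithium enolate 25 (not isolated)
Conditions: LiBH(sec-Bu)3, THF, −78 °C; then N-(5-chloro-2-pyridyl)triflimide (Comins' reagent), −78 → 0 °C
Reagents that add atoms: N-(5-chloropyridin-2-yl)bis(trifluoromethanesulfonyl)imide, Clc1ccc(nc1)N(S(=O)(=O)C(F)(F)F)S(=O)(=O)C(F)(F)F
Why: Conjugate hydride addition at C2 (1,2-attack is hindered by the C5 substituent) should give the C4(O)=C3 enolate regiospecifically, and O-triflation traps it.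

Step 19
Reactants: 26 alkenyl triflate
Product: 27 C4-methyl alkene
Conditions: Me2CuLi (from MeLi, CuI), Et2O, −20 °C
Reagents that add atoms: lithium dimethylcuprate, [Li+].C[Cu-]C
Why: Coupling of an alkenyl triflate with a Gilman cuprate installs C16 on C4 with the C3=C4 bond fixed; esters and silyl ethers are tolerated at this temperature.

Step 20
Reactants: 27 C4-methyl alkene
Product: 29 α-methylene ketone, via allylic alcohol 28 (not isolated)
Conditions: i-Bu2AlH, CH2Cl2, −78 → −40 °C; then aq. HCl (0.5 M), THF, 0 °C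
Reagents that add atoms: none
Why: The aluminium hydride reduces the C18 ester to the allylic alcohol and cleaves the C12 acetate; dilute acid then ionises the allylic alcohol with the help of the C9 silyl enol ether (as in a Stork–Danheiser transposition) to give the exocyclic C10=C18 enone.

Step 21
Reactants: 29 α-methylene ketone
Product: 30 9,12-diol
Conditions: (S)-Me-CBS oxazaborolidine (20 mol %), BH3·SMe2, THF, −30 °C; MeOH quench
Reagents that add atoms: none
Why: Corey–Bakshi–Shibata reduction with the alkenyl carbon C10 as the large group should deliver hydride to one face under catalyst control and set C9 (R).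

Step 22
Reactants: 30 9,12-diol
Product: 31 9,12-diacetate
Conditions: Ac2O, DMAP (cat.), pyridine, CH2Cl2, rt
Reagents that add atoms: acetic anhydride, CC(=O)OC(C)=O
Why: Both free secondary alcohols are acetylated exhaustively while O-6 is still silylated, so no selectivity is needed.

Step 23
Reactants: 31 9,12-diacetate
Product: 32 target diacetate
Conditions: HF·pyridine, THF, 0 °C → rt
Reagents that add atoms: none
Why: Acidic fluoride should remove the hindered silyl ether without acyl migration or loss of the allylic acetate.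

**Compound list**

1 | 4-methylpent-3-en-1-ol | CC(C)=CCCO | starting material
2 | 4-methylpent-3-enal | CC(C)=CCC=O | intermediate
3 | (3S,4S)-3,7-dimethylocta-1,6-dien-4-ol | C=C[C@H](C)[C@@H](O)CC=C(C)C | intermediate
4 | (3S,4S)-3,7-dimethyloct-6-ene-1,4-diol | OCC[C@H](C)[C@@H](O)CC=C(C)C | intermediate
5 | (4S,5S)-4-methyl-5-(3-methylbut-2-en-1-yl)oxolan-2-one (cis-lactone) | O=C1C[C@H](C)[C@H](CC=C(C)C)O1 | intermediate
6 | (R)-4-[(tert-butyldimethylsilyl)oxy]cyclopent-2-en-1-one | O=C1C=C[C@H](O[Si](C)(C)C(C)(C)C)C1 | starting material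
7 | (R)-4-[(tert-butyldimethylsilyl)oxy]-2-iodocyclopent-2-en-1-one | O=C1C(I)=C[C@H](O[Si](C)(C)C(C)(C)C)C1 | intermediate
8 | (8R)-8-[(tert-butyldimethylsilyl)oxy]-6-iodo-1,4-dioxaspiro[4.4]non-6-ene | IC1=C[C@H](O[Si](C)(C)C(C)(C)C)CC21OCCO2 | intermediate
9 | 6-lithio analogue of 8 (alkenyllithium) | [Li]C1=C[C@H](O[Si](C)(C)C(C)(C)C)CC21OCCO2 | intermediate
10 | (3S,4S)-1-[(8R)-8-(tert-butyldimethylsilyloxy)-1,4-dioxaspiro[4.4]non-6-en-6-yl]-4-hydroxy-3,7-dimethyloct-6-en-1-one | CC(C)=CC[C@H](O)[C@@H](C)CC(=O)C1=C[C@H](O[Si](C)(C)C(C)(C)C)CC21OCCO2 | intermediate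
11 | 4-O-acetate of 10 (C12 acetate) | CC(C)=CC[C@H](OC(C)=O)[C@@H](C)CC(=O)C1=C[C@H](O[Si](C)(C)C(C)(C)C)CC21OCCO2 | intermediate
12 | (3S,4S)-1-[(8R)-8-hydroxy-1,4-dioxaspiro[4.4]non-6-en-6-yl]-3,7-dimethyl-1-oxooct-6-en-4-yl acetate | CC(C)=CC[C@H](OC(C)=O)[C@@H](C)CC(=O)C1=C[C@H](O)CC21OCCO2 | intermediate
13 | 3-oxobutanoate of 12 at the ring (C2) hydroxyl | CC(C)=CC[C@H](OC(C)=O)[C@@H](C)CC(=O)C1=C[C@H](OC(=O)CC(C)=O)CC21OCCO2 | intermediate
14 | 2-diazo-3-oxobutanoate of 12 at the ring (C2) hydroxyl | CC(C)=CC[C@H](OC(C)=O)[C@@H](C)CC(=O)C1=C[C@H](OC(=O)C(=[N+]=[N-])C(C)=O)CC21OCCO2 | intermediate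
15 | (8R)-6-[(1Z,3S,4S)-4-acetoxy-1-(tert-butyldimethylsilyloxy)-3,7-dimethylocta-1,6-dien-1-yl]-1,4-dioxaspiro[4.4]non-6-en-8-yl 2-diazo-3-(tert-butyldimethylsilyloxy)but-3-enoate | CC(C)=CC[C@H](OC(C)=O)[C@@H](C)/C=C(\O[Si](C)(C)C(C)(C)C)C1=C[C@H](OC(=O)C(=[N+]=[N-])C(=C)O[Si](C)(C)C(C)(C)C)CC21OCCO2 | intermediate
16 | cis-divinylcyclopropane (C10–C1–C5) fused to the C18–O–C2 γ-lactone and to ring B; 1-silyloxyvinyl on C10, (Z)-C6(OTBS)=C7 alkenyl on C5, C4 ketal | O=C1O[C@@H]2CC3(OCCO3)[C@@]4(/C(O[Si](C)(C)C(C)(C)C)=C/[C@H](C)[C@H](CC=C(C)C)OC(C)=O)[C@@H]2[C@@]14C(=C)O[Si](C)(C)C(C)(C)C | intermediate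
17 | tricyclic lactone: rings A and B with C18(=O)–O–C2 lactone, silyl enol ethers C9(OTBS)=C10 and C6(OTBS)=C5, C4 ethylene ketal, 12-acetate; C1, C7, C11, C12 as in 32, O-2 cis to C10 | O=C1O[C@@H]2CC3(OCCO3)C4=C(O[Si](C)(C)C(C)(C)C)[C@H]([C@H](C)[C@H](CC=C(C)C)OC(C)=O)CC(O[Si](C)(C)C(C)(C)C)=C1[C@H]24 | intermediate
18 | C6 ketone of 17, cis ring fusion (C5 epimer of 19) | O=C1O[C@@H]2CC3(OCCO3)[C@@H]4C(=O)[C@H]([C@H](C)[C@H](CC=C(C)C)OC(C)=O)CC(O[Si](C)(C)C(C)(C)C)=C1[C@H]24 | intermediate
19 | C6 ketone of 17, trans ring fusion (C5 as in 32) | O=C1O[C@@H]2CC3(OCCO3)[C@H]4C(=O)[C@H]([C@H](C)[C@H](CC=C(C)C)OC(C)=O)CC(O[Si](C)(C)C(C)(C)C)=C1[C@H]24 | intermediate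
20 | 6-alcohol of 19 (C6 as in 32) | O=C1O[C@@H]2CC3(OCCO3)[C@H]4[C@H](O)[C@H]([C@H](C)[C@H](CC=C(C)C)OC(C)=O)CC(O[Si](C)(C)C(C)(C)C)=C1[C@H]24 | intermediate
21 | 6-O-tert-butyldimethylsilyl ether of 20 | O=C1O[C@@H]2CC3(OCCO3)[C@H]4[C@H](O[Si](C)(C)C(C)(C)C)[C@H]([C@H](C)[C@H](CC=C(C)C)OC(C)=O)CC(O[Si](C)(C)C(C)(C)C)=C1[C@H]24 | intermediate
22 | C4 ketone of 21 (ketal removed, lactone intact) | O=C1O[C@@H]2CC(=O)[C@H]4[C@H](O[Si](C)(C)C(C)(C)C)[C@H]([C@H](C)[C@H](CC=C(C)C)OC(C)=O)CC(O[Si](C)(C)C(C)(C)C)=C1[C@H]24 | intermediate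
23 | C2=C3 cyclopentenone (C4 ketone) with free C18 carboxylic acid on C10, C9 silyl enol ether, 6-OTBS, 12-acetate | OC(=O)C1=C(O[Si](C)(C)C(C)(C)C)C[C@@H]([C@H](C)[C@H](CC=C(C)C)OC(C)=O)[C@@H](O[Si](C)(C)C(C)(C)C)[C@@H]2C(=O)C=C[C@@H]12 | intermediate
24 | methyl ester of 23 | COC(=O)C1=C(O[Si](C)(C)C(C)(C)C)C[C@@H]([C@H](C)[C@H](CC=C(C)C)OC(C)=O)[C@@H](O[Si](C)(C)C(C)(C)C)[C@@H]2C(=O)C=C[C@@H]12 | intermediate
25 | lithium C4(O)=C3 enolate from conjugate reduction of 24 | COC(=O)C1=C(O[Si](C)(C)C(C)(C)C)C[C@@H]([C@H](C)[C@H](CC=C(C)C)OC(C)=O)[C@@H](O[Si](C)(C)C(C)(C)C)[C@@H]2C(O[Li])=CC[C@@H]12 | intermediate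
26 | C4 alkenyl triflate (C3=C4) | COC(=O)C1=C(O[Si](C)(C)C(C)(C)C)C[C@@H]([C@H](C)[C@H](CC=C(C)C)OC(C)=O)[C@@H](O[Si](C)(C)C(C)(C)C)[C@@H]2C(OS(=O)(=O)C(F)(F)F)=CC[C@@H]12 | intermediate
27 | C4-methyl alkene: methyl C18 ester, C9 silyl enol ether, 6-OTBS, 12-acetate | COC(=O)C1=C(O[Si](C)(C)C(C)(C)C)C[C@@H]([C@H](C)[C@H](CC=C(C)C)OC(C)=O)[C@@H](O[Si](C)(C)C(C)(C)C)[C@@H]2C(C)=CC[C@@H]12 | intermediate
28 | C18 allylic alcohol with C9 silyl enol ether, 6-OTBS, free 12-OH | OCC1=C(O[Si](C)(C)C(C)(C)C)C[C@@H]([C@H](C)[C@H](CC=C(C)C)O)[C@@H](O[Si](C)(C)C(C)(C)C)[C@@H]2C(C)=CC[C@@H]12 | intermediate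
29 | C9 ketone with exocyclic C10=C18 methylene, 6-OTBS, free 12-OH | C=C1C(=O)C[C@@H]([C@H](C)[C@H](CC=C(C)C)O)[C@@H](O[Si](C)(C)C(C)(C)C)[C@@H]2C(C)=CC[C@@H]12 | intermediate
30 | (9R)-9,12-diol, 6-OTBS | C=C1[C@H](O)C[C@@H]([C@H](C)[C@H](CC=C(C)C)O)[C@@H](O[Si](C)(C)C(C)(C)C)[C@@H]2C(C)=CC[C@@H]12 | intermediate
31 | 9,12-diacetate, 6-OTBS | C=C1[C@H](OC(C)=O)C[C@@H]([C@H](C)[C@H](CC=C(C)C)OC(C)=O)[C@@H](O[Si](C)(C)C(C)(C)C)[C@@H]2C(C)=CC[C@@H]12 | intermediate
32 | CNP0151479.2: (1R,5S,6R,7S,9R,11S,12S)-6-hydroxy-9,12-diacetoxy diterpene in the numbering above | C=C1[C@H](OC(C)=O)C[C@@H]([C@H](C)[C@H](CC=C(C)C)OC(C)=O)[C@@H](O)[C@@H]2C(C)=CC[C@@H]12 | target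

**Step count**

Total: 23 steps. Longest linear sequence: 21 steps (steps 1–4 and 7–23); steps 5–6 form the second branch.

**Steps most likely to fail**

Step 14. The epimerisation at C5 may stall or settle on the cis ring fusion, because the lactone bridge shifts the balance between the two fusions and C7 can also epimerise. Fallback: the epimerisation is moved to a later carbonyl. Setting out from 18 (DBU omitted), NaBH4 reduction should give the cis-fused 6-alcohol F1, and silylation (TBSOTf, 2,6-lutidine) its silyl ether F2. Deketalisation, elimination and esterification as in step 17 then give the C5-epimeric cyclopentenone ester F3. There H-5 is α to the C4 enone carbonyl and the lactone bridge is gone, so DBU (CH2Cl2, rt) should equilibrate C5 to the trans-4,5-disubstituted cyclopentenone, which is 24.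

Step 15. Hydride delivery at C6 may show poor facial selectivity. Fallback: inversion instead of a second reduction. Setting out from 19, the unwanted C6-epimeric alcohol F4 is inverted by a Mitsunobu reaction with chloroacetic acid (PPh3, DIAD, PhMe) to the chloroacetate F5. The chloroacetyl group is then removed with thiourea (NaHCO3, EtOH), which leaves the C12 acetate and the lactone alone, and the route is rejoined at 20.

Step 18. 1,2-Reduction of the enone carbonyl may compete with conjugate reduction, and the enolate may be protonated before it is triflated. Fallback: the two events are separated. Setting out from 24, conjugate reduction with the copper hydride [(Ph3P)CuH]6 (PhMe, rt, aqueous work-up) should give the saturated C4 ketone F6. Kinetic deprotonation at C3 (the only CH2 next to the carbonyl) with KN(SiMe3)2 in THF at −78 °C and trapping with Comins' reagent then gives 26.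

**Further compounds**

F1 | step 14 | cis-fused 6-alcohol (C5 epimer of 20) | O=C1O[C@@H]2CC3(OCCO3)[C@@H]4[C@H](O)[C@H]([C@H](C)[C@H](CC=C(C)C)OC(C)=O)CC(O[Si](C)(C)C(C)(C)C)=C1[C@H]24
F2 | step 14 | 6-O-tert-butyldimethylsilyl ether of F1 (C5 epimer of 21) | O=C1O[C@@H]2CC3(OCCO3)[C@@H]4[C@H](O[Si](C)(C)C(C)(C)C)[C@H]([C@H](C)[C@H](CC=C(C)C)OC(C)=O)CC(O[Si](C)(C)C(C)(C)C)=C1[C@H]24
F3 | step 14 | C5 epimer of cyclopentenone methyl ester 24 | COC(=O)C1=C(O[Si](C)(C)C(C)(C)C)C[C@@H]([C@H](C)[C@H](CC=C(C)C)OC(C)=O)[C@@H](O[Si](C)(C)C(C)(C)C)[C@H]2C(=O)C=C[C@@H]12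
F4 | step 15 | C6 epimer of alcohol 20 | O=C1O[C@@H]2CC3(OCCO3)[C@H]4[C@@H](O)[C@H]([C@H](C)[C@H](CC=C(C)C)OC(C)=O)CC(O[Si](C)(C)C(C)(C)C)=C1[C@H]24
F5 | step 15 | 6-O-chloroacetate of 20 (C6 as in 32) | O=C1O[C@@H]2CC3(OCCO3)[C@H]4[C@H](OC(=O)CCl)[C@H]([C@H](C)[C@H](CC=C(C)C)OC(C)=O)CC(O[Si](C)(C)C(C)(C)C)=C1[C@H]24
F6 | step 18 | saturated C4 ketone (2,3-dihydro 24) | COC(=O)C1=C(O[Si](C)(C)C(C)(C)C)C[C@@H]([C@H](C)[C@H](CC=C(C)C)OC(C)=O)[C@@H](O[Si](C)(C)C(C)(C)C)[C@@H]2C(=O)CC[C@@H]12
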